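**Retrosynthetic overview**

1. Target 24 is cut at the two carboxyl protecting groups (allyl) and at the C6–O acyl bond; the trienoic acid 21 comes from sorbaldehyde by Doebner condensation.
2. The 6β-oxygen is traced to C12: a γ-lactone C12(=O)–O–C6, closed by 1,5-hydrogen transfer to an amidyl radical on the axial C12 amide. C12 is attached at C8 by carbonylation of an enol triflate, and the cis C8/C9 pair is set by α-face hydrogenation.
3. Feature on which the strategy rests: ring A (C1–C5, C10; gem-dimethyl on C4, angular methyl on C10) trans-fused to ring B (C5–C10), with carboxyl carbon C11 on C9 next to a functionalised C8. This is a head-to-tail geranyl chain capped by an acetoacetate unit (C8–C9–C11).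
4. Key disconnection: bonds C4–C5 and C9–C10, made in one proton-initiated cation–alkene cascade from the acyclic β-keto ester 4, which is one step from 1 and 2.
5. Ring order: rings A and B together in step 2; the lactone ring is temporary (made in step 6, opened in step 8).

Key step: step 2

Assumptions: Drimane numbering is used throughout, also for acyclic 4 (its C10=C11 alkene is C3=C4, its C6=C7 alkene is C5=C10, its C2 is C9, its C3 is C8, its C1 is C11). The (R)-configured binaphthol ligand is taken to give the 5S,10S series, as it does with aryl and hydroxyl terminators; if the sense proves opposite, the (S) ligand is used.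

**Route**

Step 1
Reactants: 1 methyl acetoacetate; 2 geranyl bromide
Product: 4 methyl (6E)-7,11-dimethyl-3-oxododeca-6,10-dienoate, via acetoacetate dianion 3 (not isolated)
Conditions: NaH, THF, 0 °C; n-BuLi, 0 °C; then 2, 0 °C to rt; 1 M HCl quench
Reagents that add atoms: none
Why: Alkylation of the acetoacetate dianion at its more reactive terminal (γ) carbon by SN2 on the primary allylic bromide (Weiler dianion alkylation), which leaves the E alkene untouched.

Step 2
Reactants: 4 methyl (6E)-7,11-dimethyl-3-oxododeca-6,10-dienoate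
Product: 5 methyl (5S,9R,10S)-8-oxo-12-nordriman-11-oate (trans-decalin; 5α-H, 10β-CH3, equatorial 9β-ester)
Conditions: SnCl4 (2.0 equiv), (R)-2'-methoxy-1,1'-binaphthalen-2-ol (2.2 equiv), toluene, −78 °C, slow addition of 4; aq. NaHCO3
Reagents that add atoms: none
Why: Proposed new method: the phenolic proton of the tin-bound binaphthol, made strongly acidic by SnCl4, is transferred to C3 on one face of the terminal C3=C4 alkene; the C4 cation is attacked by C5 of the E alkene, the C10 cation by the enol carbon C9 of the tin-chelated β-keto ester, and loss of the enol proton gives 5. The closest known reactions are the SnCl4-promoted cyclisation of this same keto ester to racemic 5, started by an achiral tin-activated protic acid, and the enantioselective proton-initiated cyclisation of geranyl arenes and homogeranyl alcohols by SnCl4–binaphthol monoether acids; joining the chiral proton source to the keto ester terminator is the untested part. Ring A closes 6-endo at the C5=C10 alkene (bond C4–C5) and ring B closes 6-endo at the C8=C9 enol (bond C9–C10), both in one chair–chair fold. For C5 and C10 the absolute configuration follows from the alkene face that the chiral acid protonates and the trans relation from anti addition across the E C5=C10 bond; C9 takes the equatorial ester in the chair transition state and, as an epimerisable β-keto ester centre, also by equilibration. The step needs enantioface-selective protonation to outrun achiral protonation (HCl–SnCl4 from tin enolate formation, or free SnCl4 with traces of water) and initiation at C3=C4 only; ligand in excess over tin, toluene at −78 °C, slow addition of 4 and the better accessibility of the terminal isopropylidene alkene are relied on for this.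

Step 3
Reactants: 5 methyl (5S,9R,10S)-8-oxo-12-nordriman-11-oate
Product: 7 methyl (5S,10S)-8-(trifluoromethylsulfonyloxy)-12-nordrim-8-en-11-oate, via sodium enolate 6 (not isolated)
Conditions: NaH, THF–DMF, 0 °C; PhNTf2, 0 °C to rt; cold 0.5 M HCl wash
Reagents that add atoms: N-phenylbis(trifluoromethanesulfonimide), O=S(=O)(N(c1ccccc1)S(=O)(=O)C(F)(F)F)C(F)(F)F
Why: O-sulfonylation of the chelated β-keto ester enolate (enol triflate formation) gives the C8 triflate conjugated with the C11 ester; the C9 centre is erased on purpose and C5 and C10 are not touched.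

Step 4
Reactants: 7 methyl (5S,10S)-8-(trifluoromethylsulfonyloxy)-12-nordrim-8-en-11-oate
Product: 9 methyl (5S,10S)-12-amino-12-oxodrim-8-en-11-oate (primary amide C12 on C8, ester C11 on C9), via bis(trimethylsilyl) amide 8 (not isolated)
Conditions: Pd(OAc)2 (5 mol %), 1,3-bis(diphenylphosphino)propane (10 mol %), CO (1 atm), HN(SiMe3)2, iPr2NEt, DMF, 70 °C; then MeOH, rt
Reagents that add atoms: carbon monoxide, [C-]#[O+]; hexamethyldisilazane, C[Si](C)(C)N[Si](C)(C)C
Why: Palladium-catalysed aminocarbonylation of a vinyl triflate (oxidative addition of zerovalent palladium, CO insertion, acyl transfer to the silylamine as ammonia equivalent) installs C12 directly as an amide, so C11 and C12 are differentiated from the start, and the silyl groups keep nitrogen from closing an imide onto the C11 ester while hot.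

Step 5
Reactants: 9 methyl (5S,10S)-12-amino-12-oxodrim-8-en-11-oate
Product: 10 methyl 12-amino-12-oxo-8αH,9αH-driman-11-oate (C12 amide β-axial on C8, C11 ester β-equatorial on C9)
Conditions: H2 (80 bar), PtO2, AcOH, 40 °C
Reagents that add atoms: none
Why: Heterogeneous syn-hydrogenation of the tetrasubstituted C8=C9 alkene from the α face, opposite the axial C10 methyl, should place both new hydrogens α and hence C11 and C12 both β (cis), which sets C8 and resets C9.

Step 6
Reactants: 10 methyl 12-amino-12-oxo-8αH,9αH-driman-11-oate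
Product: 14 methyl 8αH-driman-12,6β-olid-11-oate (γ-lactone C12(=O)–O–C6, C11 methyl ester), via N-iodoamide 11 (not isolated), via 6α-iodo amide 12 (not isolated), via iminolactone hydroiodide 13 (not isolated)
Conditions: t-BuOCl, NaI, MeCN, 0 °C, dark (gives t-BuOI); 10; then hν (tungsten lamp), rt; then H2O–THF, rt
Reagents that add atoms: water, O
Why: Barton-type N-iodoamide photolysis in the Hofmann–Löffler–Freytag manifold: N–I homolysis gives an amidyl radical on the axial C12 amide that can reach only the syn-axial 6β-H by 1,5-hydrogen transfer through a six-membered transition state, iodine is transferred to the open α face of the C6 radical, the amide oxygen displaces it from the β face, and water hydrolyses the iminolactone, so O6 can only be β.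

Step 7
Reactants: 14 methyl 8αH-driman-12,6β-olid-11-oate
Product: 15 8αH-driman-12,6β-olid-11-oic acid
Conditions: LiI, pyridine, reflux; then 1 M HCl
Reagents that add atoms: none
Why: Nucleophilic ester cleavage by SN2 attack of iodide at the methyl carbon frees the hindered C11 acid without attack at a carbonyl, leaves the lactone (which offers no accessible sp3 carbon) intact, and touches no stereocentre.

Step 8
Reactants: 15 8αH-driman-12,6β-olid-11-oic acid
Product: 17 diallyl 6β-hydroxy-8αH-drimane-11,12-dioate, via dicaesium hydroxy dicarboxylate 16 (not isolated)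
Conditions: CsOH·H2O (2.1 equiv), THF–H2O, rt; evaporate to dryness; allyl bromide, DMF, 0 °C
Reagents that add atoms: caesium hydroxide, [Cs+].[OH-]; allyl bromide, C=CCBr
Why: Saponification opens the lactone by acyl–oxygen cleavage (C6–O bond and configuration kept, C8 not enolisable as a carboxylate), and O-alkylation of the dicaesium dicarboxylate without added base at low temperature gives both allyl esters while limiting re-closure of the lactone.

Step 9
Reactants: 18 (2E,4E)-hexa-2,4-dienal; 19 malonic acid
Product: 21 (2E,4E,6E)-octa-2,4,6-trienoic acid, via dienylidenemalonic acid 20 (not isolated)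
Conditions: pyridine, piperidine (cat.), 90 °C; then 2 M HCl
Reagents that add atoms: none
Why: Knoevenagel–Doebner condensation followed by decarboxylation in the flask gives the new C2=C3 alkene in the E configuration, conjugated with the existing E,E-diene.

Step 10
Reactants: 17 diallyl 6β-hydroxy-8αH-drimane-11,12-dioate; 21 (2E,4E,6E)-octa-2,4,6-trienoic acid
Product: 23 diallyl 6β-[(2E,4E,6E)-octa-2,4,6-trienoyloxy]-8αH-drimane-11,12-dioate, via trichlorobenzoyl mixed anhydride 22 (not isolated)
Conditions: 21, 2,4,6-trichlorobenzoyl chloride, Et3N, toluene, rt; then 17, DMAP, toluene, rt to 50 °C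
Reagents that add atoms: none
Why: Yamaguchi esterification, in which DMAP turns the mixed anhydride into an acylpyridinium ion reactive enough to acylate the hindered axial 6β-hydroxyl at oxygen, with retention at C6.

Step 11
Reactants: 23 diallyl 6β-[(2E,4E,6E)-octa-2,4,6-trienoyloxy]-8αH-drimane-11,12-dioate
Product: 24 (5S,6R,8S,9S,10S)-6-[(2E,4E,6E)-octa-2,4,6-trienoyloxy]drimane-11,12-dioic acid (6β-acyloxy, 8β- and 9β-CO2H)
Conditions: Pd(PPh3)4 (5 mol %), N-methylaniline, THF, rt
Reagents that add atoms: none
Why: Tsuji–Trost deallylation, in which zerovalent palladium ionises both allyl esters to π-allyl complexes that N-methylaniline captures, under neutral conditions that spare the trienoate ester, the polyene geometry and the epimerisable axial C8 centre.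

**Compound list**

1 | methyl acetoacetate | COC(=O)CC(C)=O | starting material
2 | geranyl bromide | CC(C)=CCC/C(C)=C/CBr | starting material
3 | sodium lithium dianion of methyl acetoacetate | [Li+].[Na+].[CH2-]C([O-])=CC(=O)OC | intermediate
4 | methyl (6E)-7,11-dimethyl-3-oxododeca-6,10-dienoate | COC(=O)CC(=O)CC/C=C(\C)CCC=C(C)C | intermediate
5 | methyl (5S,9R,10S)-8-oxo-12-nordriman-11-oate | C1CC(=O)[C@H](C(=O)OC)[C@@]2(C)CCCC(C)(C)[C@H]12 | intermediate
6 | sodium enolate of 5 | [Na+].C1CC([O-])=C(C(=O)OC)[C@@]2(C)CCCC(C)(C)[C@H]12 | intermediate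
7 | methyl (5S,10S)-8-(trifluoromethylsulfonyloxy)-12-nordrim-8-en-11-oate | C1CC(OS(=O)(=O)C(F)(F)F)=C(C(=O)OC)[C@@]2(C)CCCC(C)(C)[C@H]12 | intermediate
8 | methyl (5S,10S)-12-[bis(trimethylsilyl)amino]-12-oxodrim-8-en-11-oate | C1CC(C(=O)N([Si](C)(C)C)[Si](C)(C)C)=C(C(=O)OC)[C@@]2(C)CCCC(C)(C)[C@H]12 | intermediate
9 | methyl (5S,10S)-12-amino-12-oxodrim-8-en-11-oate | C1CC(C(N)=O)=C(C(=O)OC)[C@@]2(C)CCCC(C)(C)[C@H]12 | intermediate
10 | methyl 12-amino-12-oxo-8αH,9αH-driman-11-oate | C1C[C@H](C(N)=O)[C@H](C(=O)OC)[C@@]2(C)CCCC(C)(C)[C@H]12 | intermediate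
11 | methyl 12-(iodoamino)-12-oxo-8αH,9αH-driman-11-oate | C1C[C@H](C(=O)NI)[C@H](C(=O)OC)[C@@]2(C)CCCC(C)(C)[C@H]12 | intermediate
12 | methyl 12-amino-6α-iodo-12-oxo-8αH,9αH-driman-11-oate | I[C@H]1C[C@H](C(N)=O)[C@H](C(=O)OC)[C@@]2(C)CCCC(C)(C)[C@H]12 | intermediate
13 | methyl 12-imino-8αH-driman-12,6β-olid-11-oate hydroiodide | [I-].[NH2+]=C3O[C@@H]1C[C@H]3[C@H](C(=O)OC)[C@@]2(C)CCCC(C)(C)[C@H]12 | intermediate
14 | methyl 8αH-driman-12,6β-olid-11-oate | O=C3O[C@@H]1C[C@H]3[C@H](C(=O)OC)[C@@]2(C)CCCC(C)(C)[C@H]12 | intermediate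
15 | 8αH-driman-12,6β-olid-11-oic acid | O=C3O[C@@H]1C[C@H]3[C@H](C(=O)O)[C@@]2(C)CCCC(C)(C)[C@H]12 | intermediate
16 | dicaesium 6β-hydroxy-8αH-drimane-11,12-dioate | [Cs+].[Cs+].O[C@@H]1C[C@H](C(=O)[O-])[C@H](C(=O)[O-])[C@@]2(C)CCCC(C)(C)[C@H]12 | intermediate
17 | diallyl 6β-hydroxy-8αH-drimane-11,12-dioate | O[C@@H]1C[C@H](C(=O)OCC=C)[C@H](C(=O)OCC=C)[C@@]2(C)CCCC(C)(C)[C@H]12 | intermediate
18 | (2E,4E)-hexa-2,4-dienal | C/C=C/C=C/C=O | starting material
19 | malonic acid | OC(=O)CC(=O)O | starting material
20 | 2-[(2E,4E)-hexa-2,4-dien-1-ylidene]malonic acid | C/C=C/C=C/C=C(C(=O)O)C(=O)O | intermediate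
21 | (2E,4E,6E)-octa-2,4,6-trienoic acid | C/C=C/C=C/C=C/C(=O)O | intermediate
22 | (2E,4E,6E)-octa-2,4,6-trienoic 2,4,6-trichlorobenzoic anhydride | C/C=C/C=C/C=C/C(=O)OC(=O)c1c(Cl)cc(Cl)cc1Cl | intermediate
23 | diallyl 6β-[(2E,4E,6E)-octa-2,4,6-trienoyloxy]-8αH-drimane-11,12-dioate | C/C=C/C=C/C=C/C(=O)O[C@@H]1C[C@H](C(=O)OCC=C)[C@H](C(=O)OCC=C)[C@@]2(C)CCCC(C)(C)[C@H]12 | intermediate
24 | (5S,6R,8S,9S,10S)-6-[(2E,4E,6E)-octa-2,4,6-trienoyloxy]drimane-11,12-dioic acid (CNP0462207.1) | C/C=C/C=C/C=C/C(=O)O[C@@H]1C[C@H](C(=O)O)[C@H](C(=O)O)[C@@]2(C)CCCC(C)(C)[C@H]12 | target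

**Step count**

Total steps: 11. Longest linear sequence: 10 (steps 1–8, 10, 11); step 9 is the side branch.

**Steps most likely to fail**

1. Step 2 (proposed new method). The β-keto ester may pull SnCl4 off the chiral ligand, so that protonation by achiral acid erodes the enantiomeric purity, or the cascade may stop after ring A. Fallback from 4, returning at 5: SnCl4 alone (CH2Cl2, 0 °C to rt) closes both rings without enantiocontrol to give racemic methyl 8-oxo-12-nordriman-11-oate F1. Condensation with (S)-1-phenylethylamine (TsOH cat., toluene, Dean–Stark) removes the C9 centre and gives two diastereomeric enamino esters. The (5S,10S) isomer, methyl 8-{[(1S)-1-phenylethyl]amino}-12-nordrim-8-en-11-oate F2, is separated by crystallisation or chromatography and hydrolysed (aq. HCl, THF) to 5, with C9 settling again as the equatorial ester.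

2. Step 5. The tetrasubstituted, doubly acceptor-substituted alkene next to the quaternary C10 may not hydrogenate, or forcing conditions may erode face control. Fallback from 5, returning at 10, with the C8 hydrogen delivered by hydroboration of an exocyclic alkene instead:
   - Methylenation of the C8 ketone (Zn, CH2Br2, TiCl4, THF–CH2Cl2) gives methyl drim-8(12)-en-11-oate F3.
   - 9-BBN adds from the α face, away from the axial C10 methyl, to give the B-alkyl borane methyl 12-(9-borabicyclo[3.3.1]nonan-9-yl)-8αH-driman-11-oate F4; oxidation with NaBO3·4H2O gives methyl 12-hydroxy-8αH-driman-11-oate F5 with the CH2OH β-axial.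
   - Oxidation near neutral pH (TEMPO, NaOCl cat., NaClO2, phosphate buffer) gives 11-methyl hydrogen 8αH-drimane-11,12-dioate F6.
   - Carbonyldiimidazole gives the acyl imidazolide methyl 12-(imidazol-1-yl)-12-oxo-8αH-driman-11-oate F7, and ammonia converts it into 10.

3. Step 10. Re-closure of the γ-lactone (the 6β-hydroxyl attacking the neighbouring C12 allyl ester under base) may outrun intermolecular acylation of the hindered axial alcohol by the conjugated acyl donor. Fallback from 17, returning at 23, building the acyl chain in two stages: the small, far more electrophilic diethylphosphonoacetyl chloride (pyridine, DMAP cat., CH2Cl2, −20 to 0 °C) gives diallyl 6β-[(diethoxyphosphoryl)acetoxy]-8αH-drimane-11,12-dioate F8. Horner–Wadsworth–Emmons olefination with 18 (LiCl, DBU, MeCN, Masamune–Roush conditions) then forms the E C2=C3 bond of the trienoate and gives 23.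

**Further compounds**

F1 | step 2 | racemic methyl 8-oxo-12-nordriman-11-oate | C1CC(=O)[C@H](C(=O)OC)[C@@]2(C)CCCC(C)(C)[C@H]12.C1CC(=O)[C@@H](C(=O)OC)[C@]2(C)CCCC(C)(C)[C@@H]12
F2 | step 2 | methyl (5S,10S)-8-{[(1S)-1-phenylethyl]amino}-12-nordrim-8-en-11-oate | C1CC(N[C@@H](C)c3ccccc3)=C(C(=O)OC)[C@@]2(C)CCCC(C)(C)[C@H]12
F3 | step 5 | methyl drim-8(12)-en-11-oate | C1CC(=C)[C@H](C(=O)OC)[C@@]2(C)CCCC(C)(C)[C@H]12
F4 | step 5 | methyl 12-(9-borabicyclo[3.3.1]nonan-9-yl)-8αH-driman-11-oate | C1C[C@H](CB3C4CCCC3CCC4)[C@H](C(=O)OC)[C@@]2(C)CCCC(C)(C)[C@H]12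
F5 | step 5 | methyl 12-hydroxy-8αH-driman-11-oate | C1C[C@H](CO)[C@H](C(=O)OC)[C@@]2(C)CCCC(C)(C)[C@H]12
F6 | step 5 | 11-methyl hydrogen 8αH-drimane-11,12-dioate | C1C[C@H](C(=O)O)[C@H](C(=O)OC)[C@@]2(C)CCCC(C)(C)[C@H]12
F7 | step 5 | methyl 12-(imidazol-1-yl)-12-oxo-8αH-driman-11-oate | C1C[C@H](C(=O)n3ccnc3)[C@H](C(=O)OC)[C@@]2(C)CCCC(C)(C)[C@H]12
F8 | step 10 | diallyl 6β-[(diethoxyphosphoryl)acetoxy]-8αH-drimane-11,12-dioate | CCOP(=O)(OCC)CC(=O)O[C@@H]1C[C@H](C(=O)OCC=C)[C@H](C(=O)OCC=C)[C@@]2(C)CCCC(C)(C)[C@H]12
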